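Numbering: C1 (quaternary, CH3), C2 and C3 (CH2), C4 (C(OH)iPr), C5 (fusion CH), C6 (CH–O-aroyl), C7 (CH2), C8 (=C–CH3), C9 (=CH), C10 (CH–O-isovaleryl). β is the face of the C1 methyl. The target is the cis-fused (1R,4S,5S,6R,10S) isomer, with CH3-1, H-5 and OH-4 β and with iPr-4, O-6 and O-10 α.
Cuts, in retrosynthetic order: O10–acyl, C10–H, C8–CH3 with the C8=C9 unsaturation, C4–O, C5–H (paired with a C3–O bond, allylic transposition), C6–O(aroyl), then C4–C5 (five-membered ring), then C1–C2 and C1–CH3.
Enabling feature: in the seven-membered ring (C1, C5, C6, C7, C8, C9, C10) the quaternary C1 is flanked by C5 and C10. Drawn as two carbonyls, these are the enantiotopic halves of a mirror-symmetric 2,2-disubstituted cycloheptane-1,3-dione. The C2–C3(=O)–C4 arm on C1 brings a nucleophilic C4 next to C5, so a single C4–C5 bond closes the five-membered ring (C1–C2–C3–C4–C5) and makes C1 stereogenic.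
Forward order: the seven-membered ring is bought and C1 is alkylated twice. The five-membered ring is closed by the desymmetrising aldol condensation. O-6, H-5 and OH-4 are then placed around the former enone, and C8–CH3, C8=C9 and the C10 ester are built last from the surviving ketone.
Stereochemistry: C1 comes from the amino-acid catalyst. C6 comes from β-face oxygenation followed by Mitsunobu inversion. C5 comes from a CBS-set C3 carbinol relayed by a suprafacial diazene retro-ene. C4 and C10 come from attack on the convex β face of the cis-fused bicycle.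

Key step: step 3

Assumption: useful induction in step 3 is expected by extrapolation from the six-ring closures; the five-ring closure is run with whichever enantiomer of phenylalanine delivers the R quaternary centre.

Step 1
Reactants: 1 cycloheptane-1,3-dione; 2 iodomethane
Product: 3 2-methylcycloheptane-1,3-dione
Conditions: K2CO3, MeI (1.0 equiv), acetone, reflux
Reagents that add atoms: iodomethane (2), CI
Why: C-alkylation of the stabilised β-diketone enolate with a small soft electrophile should form C1–CH3, and one equivalent of MeI limits a second methylation.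

Step 2
Reactants: 3 2-methylcycloheptane-1,3-dione; 4 1-bromo-4-methylpentan-2-one
Product: 5 2-methyl-2-(4-methyl-2-oxopentyl)cycloheptane-1,3-dione
Conditions: K2CO3, acetone, rt
Reagents that add atoms: 1-bromo-4-methylpentan-2-one (4), CC(C)CC(=O)CBr
Why: A second β-dicarbonyl C-alkylation (SN2 on the activated α-bromoketone) forms C1–C2 and the prochiral quaternary carbon, while the weak heterogeneous base avoids retro-Claisen opening and premature racemic aldolisation.

Step 3
Reactants: 5 2-methyl-2-(4-methyl-2-oxopentyl)cycloheptane-1,3-dione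
Product: 7 (8aR)-3-isopropyl-8a-methyl-4,5,6,7-tetrahydroazulene-2,8(1H,8aH)-dione, via cis-fused ketol 6 (not isolated)
Conditions: the appropriate phenylalanine enantiomer (0.3 equiv), PPTS (0.3 equiv), DMSO, 60 °C
Reagents that add atoms: none
Why: Proposed new method: the primary amino acid condenses with the unhindered side-chain C3 ketone (both ring ketones are neopentyl), the derived secondary enamine C3=C4 adds through C4 to one ring carbonyl that is hydrogen-bonded to the catalyst carboxyl group, hydrolysis releases ketol 6, and acid-assisted loss of water gives the tetrasubstituted C4=C5 enone 7. The closest known reactions are the Hajos–Parrish–Eder–Sauer–Wiechert desymmetrisation of 2,2-disubstituted cycloalkane-1,3-diones, which closes six-membered rings and for α-branched enones works best with phenylalanine plus an acid, and the amine-salt- or base-mediated condensation of 1,4-diketones to cyclopentenones; their union on a seven-membered dione has not been shown. The five-membered ring C1–C2–C3–C4–C5 closes in the 5-(enolendo)-exo-trig mode, which Baldwin's enolate rules rate as unfavourable although every 1,4-diketone-to-cyclopentenone condensation follows it, so a small primary amine, heat, an acid co-catalyst and the irreversible dehydration are used to draw the reversible addition forward. C1 is the only lasting stereocentre and is fixed by the catalyst's choice between the enantiotopic carbonyls (the one attacked becomes C5, the other stays as C10), the phenylalanine enantiomer being chosen to give the R configuration. Site selectivity is secured by the substrate: the enamine toward C2 could only close a three-membered ring, aldol attack of C6 or C9 on C3 gives bridged ketols that cannot dehydrate without a bridgehead alkene and therefore revert, and quaternary C1 blocks Paal–Knorr pyrrole formation from the 1,4-dicarbonyl pairs.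

Step 4
Reactants: 7 (R)-enedione
Product: 8 C10 ethylene ketal of 7 (C3 enone untouched)
Conditions: TMSOCH2CH2OTMS, TMSOTf (cat.), CH2Cl2, −78 to −20 °C
Reagents that add atoms: 1,2-bis(trimethylsilyloxy)ethane, C[Si](C)(C)OCCO[Si](C)(C)C
Why: Noyori ketalisation distinguishes the saturated C10 ketone from the conjugated, isopropyl-shielded C3 carbonyl, which is much less electrophilic.

Step 5
Reactants: 8 enone ketal
Product: 9 C3 O-TBS 3,5-dienol ether (C3=C4 and C5=C6)
Conditions: TBSOTf, Et3N, CH2Cl2, 0 °C
Reagents that add atoms: TBSOTf, CC(C)(C)[Si](C)(C)OS(=O)(=O)C(F)(F)F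
Why: Soft enolisation (O-silylation, then loss of the γ-proton at C6) should give the extended dienol silyl ether, because the α′-protons at C2 are neopentyl and C1 carries no proton.

Step 6
Reactants: 9 dienol silyl ether
Product: 10 6β-hydroxy enone (1R,6S)
Conditions: mCPBA, CH2Cl2, −20 °C
Reagents that add atoms: mCPBA, OOC(=O)c1cccc(Cl)c1
Why: In this vinylogous Rubottom oxidation the peracid should deliver oxygen to the trisubstituted C5=C6 end (C4 is shielded by isopropyl) with return of the enone, and it should arrive on the β face because the pseudo-axial dioxolane oxygen on C10 lies under the α face, which sets 6β-OH.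

Step 7
Reactants: 11 4-hydroxybenzoic acid
Product: 13 4-(triisopropylsilyloxy)benzoic acid, via bis-silylated benzoate 12 (not isolated)
Conditions: TIPSCl (2.2 equiv), imidazole, DMF, rt; then K2CO3, THF/MeOH/H2O, rt; HCl to pH 3
Reagents that add atoms: TIPSCl, CC(C)[Si](Cl)(C(C)C)C(C)C
Why: Exhaustive silylation followed by selective hydrolysis of the far more labile silyl ester leaves an aryl TIPS ether that tolerates the later acid, cuprate and hydride steps.

Step 8
Reactants: 10 6β-hydroxy enone; 13 4-(triisopropylsilyloxy)benzoic acid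
Product: 14 6α-[4-(triisopropylsilyloxy)benzoyloxy] enone (1R,6R)
Conditions: PPh3, DIAD, THF, 0 °C to rt
Reagents that add atoms: 4-(triisopropylsilyloxy)benzoic acid (13), OC(=O)c1ccc(O[Si](C(C)C)(C(C)C)C(C)C)cc1
Why: Mitsunobu esterification displaces the activated allylic 6β-oxyphosphonium group by carboxylate in an SN2 sense and so inverts C6 to the 6α (R) configuration of the target.

Step 9
Reactants: 14 6α-aroyloxy enone
Product: 15 3α-allylic alcohol (1R,3S,6R)
Conditions: (R)-2-methyl-CBS-oxazaborolidine (20 mol %), BH3·SMe2, THF, −30 °C; MeOH quench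
Reagents that add atoms: none
Why: Corey–Bakshi–Shibata 1,2-reduction treats the α-isopropyl alkenyl arm as the large group and C2H2 as the small one, so the (R)-catalyst should deliver hydride to the β face, which is also the more open face of the substrate, and give the 3α (S) carbinol while ester, ketal and silyl ether stay inert.

Step 10
Reactants: 15 3α-allylic alcohol
Product: 18 cis-fused C3=C4 alkene with H-5 β, via sulfonylhydrazine adduct 16 (not isolated), via allylic diazene 17 (not isolated)
Conditions: 2-nitrobenzenesulfonylhydrazide (NBSH), PPh3, DEAD, THF, −30 °C; then rt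
Reagents that add atoms: none
Why: In the Myers reductive allylic transposition the Mitsunobu displacement inverts C3 to 3β-N, warming expels sulfinic acid to give the 3β-diazene, and its suprafacial retro-ene loss of N2 hands hydrogen to the β face of C5, which removes the C3 oxygen, moves the alkene to C3=C4 and sets the cis ring fusion.

Step 11
Reactants: 18 cis-fused C3=C4 alkene
Product: 19 4β-tertiary alcohol (4α-isopropyl)
Conditions: Co(acac)2 (cat.), PhSiH3, O2 (1 atm), THF, rt
Reagents that add atoms: dioxygen, O=O
Why: Mukaiyama hydration (hydrogen-atom transfer to C3, Markovnikov tertiary radical at C4, capture by O2 and in situ reduction) acts on the only alkene present, and O2 should approach the convex β face, syn to the small H-5 and anti to the C6 branch, giving 4β-OH.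

Step 12
Reactants: 19 tertiary alcohol ketal
Product: 20 C10 ketone
Conditions: 1 M HCl, THF, rt
Reagents that add atoms: water, O
Why: Acid-catalysed ketal hydrolysis frees the C10 ketone, since the non-allylic tertiary alcohol, the benzoate and the aryl TIPS ether tolerate dilute acid and the 4β-OH cannot bridge to C10, which leaves C1 on the α face.

Step 13
Reactants: 20 C10 ketone
Product: 21 C9=C10 TMS enol ether with C4 O-TMS
Conditions: TMSOTf (2.5 equiv), Et3N, CH2Cl2, 0 °C
Reagents that add atoms: TMSOTf, C[Si](C)(C)OS(=O)(=O)C(F)(F)F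
Why: Soft enolisation can only go toward C9 because C1 is quaternary, and the same reagent caps the tertiary C4 alcohol as a TMS ether that shields it from the cuprate.

Step 14
Reactants: 21 bis-TMS compound
Product: 22 C8=C9 enone (C10 ketone)
Conditions: Pd(OAc)2 (1.0 equiv), MeCN, rt
Reagents that add atoms: none
Why: Saegusa–Ito oxidation (palladation at C9, β-hydride elimination of H-8) introduces the enone under nearly neutral conditions that should not provoke vinylogous elimination of the C6 ester.

Step 15
Reactants: 22 C8=C9 enone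
Product: 23 8-methyl C9=C10 TMS enol ether
Conditions: Me2CuLi (from CuI and MeLi), TMSCl, Et2O/THF, −78 °C
Reagents that add atoms: Me2CuLi, [Li+].C[Cu-]C; TMSCl, C[Si](C)(C)Cl
Why: TMSCl-accelerated 1,4-addition of Me2CuLi forms C8–CH3 and traps the enolate regiospecifically while the aryl ester is inert at −78 °C, and the methyl is expected on the convex β face although this centre is erased in the next step.

Step 16
Reactants: 23 8-methyl TMS enol ether
Product: 24 8-methyl C8=C9 enone
Conditions: Pd(OAc)2 (1.0 equiv), MeCN, rt
Reagents that add atoms: none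
Why: A second Saegusa–Ito oxidation removes the tertiary H-8 by β-hydride elimination, the only β-hydrogen available to palladium at C9, and gives the conjugated trisubstituted alkene.

Step 17
Reactants: 24 8-methyl enone
Product: 25 10α-allylic alcohol (10S)
Conditions: NaBH4, CeCl3·7H2O, MeOH, −78 to −40 °C
Reagents that add atoms: none
Why: Luche 1,2-reduction should deliver hydride to the convex β face of C10, anti to the C1–C5 bond (Felkin–Anh), because the α face is closed by the cyclopentane ring with its α-isopropyl group and by the α-aroyloxy group, which sets 10α-OH.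

Step 18
Reactants: 25 10α-allylic alcohol; 26 3-methylbutanoyl chloride
Product: 27 10α-isovalerate (C4 O-TMS, phenol O-TIPS)
Conditions: pyridine, DMAP (cat.), CH2Cl2, 0 °C to rt
Reagents that add atoms: 3-methylbutanoyl chloride (26), CC(C)CC(=O)Cl
Why: DMAP-catalysed acylation of the only free hydroxyl forms the ester with retention at C10.

Step 19
Reactants: 27 protected diester
Product: 28 target, (1R,4S,5S,6R,10S)-4-hydroxy-6-(4-hydroxybenzoyloxy)-10-(3-methylbutanoyloxy)dauc-8-ene
Conditions: TBAF, AcOH, THF, 0 °C
Reagents that add atoms: none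
Why: Fluoride-induced desilylation cleaves both Si–O bonds, and the acetic acid buffer keeps the released phenoxide from starting ester migration or cleavage, so no stereocentre is touched.

Compound list
1 | cycloheptane-1,3-dione | O=C1CCCCC(=O)C1 | starting material
2 | iodomethane | CI | starting material
3 | 2-methylcycloheptane-1,3-dione | CC1C(=O)CCCCC1=O | intermediate
4 | 1-bromo-4-methylpentan-2-one | CC(C)CC(=O)CBr | starting material
5 | 2-methyl-2-(4-methyl-2-oxopentyl)cycloheptane-1,3-dione (achiral triketone) | CC(C)CC(=O)CC1(C)C(=O)CCCCC1=O | intermediate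
6 | cis-fused ketol: 5β-hydroxy, 1β-methyl, C3 and C10 ketones, C4 isopropyl (C4 configuration open, lost on dehydration) | C1CC(=O)[C@]2(C)CC(=O)C(C(C)C)[C@]2(O)CC1 | intermediate
7 | (8aR)-3-isopropyl-8a-methyl-4,5,6,7-tetrahydroazulene-2,8(1H,8aH)-dione (C4=C5 enone, C3 and C10 ketones) | CC(C)C1=C2CCCCC(=O)[C@]2(C)CC1=O | intermediate
8 | C10 ethylene ketal of 7 | C1CC2(OCCO2)[C@]3(C)CC(=O)C(C(C)C)=C3CC1 | intermediate
9 | C3 O-TBS 3,5-dienol ether of 8 | C1CC2(OCCO2)[C@]3(C)CC(O[Si](C)(C)C(C)(C)C)=C(C(C)C)C3=CC1 | intermediate
10 | 6β-hydroxy enone (1R,6S), C10 ketal | C1CC2(OCCO2)[C@]3(C)CC(=O)C(C(C)C)=C3[C@@H](O)C1 | intermediate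
11 | 4-hydroxybenzoic acid | OC(=O)c1ccc(O)cc1 | starting material
12 | triisopropylsilyl 4-(triisopropylsilyloxy)benzoate | CC(C)[Si](C(C)C)(C(C)C)OC(=O)c1ccc(O[Si](C(C)C)(C(C)C)C(C)C)cc1 | intermediate
13 | 4-(triisopropylsilyloxy)benzoic acid | OC(=O)c1ccc(O[Si](C(C)C)(C(C)C)C(C)C)cc1 | intermediate
14 | 6α-[4-(triisopropylsilyloxy)benzoyloxy] enone (1R,6R), C10 ketal | C1CC2(OCCO2)[C@]3(C)CC(=O)C(C(C)C)=C3[C@H](OC(=O)c4ccc(O[Si](C(C)C)(C(C)C)C(C)C)cc4)C1 | intermediate
15 | 3α-allylic alcohol (1R,3S,6R) | C1CC2(OCCO2)[C@]3(C)C[C@H](O)C(C(C)C)=C3[C@H](OC(=O)c4ccc(O[Si](C(C)C)(C(C)C)C(C)C)cc4)C1 | intermediate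
16 | 3β-N-(2-nitrobenzenesulfonyl)hydrazine adduct | C1CC2(OCCO2)[C@]3(C)C[C@@H](N(N)S(=O)(=O)c4ccccc4[N+](=O)[O-])C(C(C)C)=C3[C@H](OC(=O)c4ccc(O[Si](C(C)C)(C(C)C)C(C)C)cc4)C1 | intermediate
17 | 3β-allylic diazene | C1CC2(OCCO2)[C@]3(C)C[C@@H](N=N)C(C(C)C)=C3[C@H](OC(=O)c4ccc(O[Si](C(C)C)(C(C)C)C(C)C)cc4)C1 | intermediate
18 | cis-fused C3=C4 alkene, H-5 β, 6α-aroyloxy, C10 ketal | C1CC2(OCCO2)[C@]3(C)CC=C(C(C)C)[C@@H]3[C@H](OC(=O)c4ccc(O[Si](C(C)C)(C(C)C)C(C)C)cc4)C1 | intermediate
19 | 4β-hydroxy-4α-isopropyl compound, C10 ketal | C1CC2(OCCO2)[C@]3(C)CC[C@](O)(C(C)C)[C@@H]3[C@H](OC(=O)c4ccc(O[Si](C(C)C)(C(C)C)C(C)C)cc4)C1 | intermediate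
20 | C10 ketone with 4β-OH and 6α-aroyloxy | C1CC(=O)[C@]2(C)CC[C@](O)(C(C)C)[C@@H]2[C@H](OC(=O)c3ccc(O[Si](C(C)C)(C(C)C)C(C)C)cc3)C1 | intermediate
21 | C9=C10 TMS enol ether, C4 O-TMS | C1C=C(O[Si](C)(C)C)[C@]2(C)CC[C@](O[Si](C)(C)C)(C(C)C)[C@@H]2[C@H](OC(=O)c3ccc(O[Si](C(C)C)(C(C)C)C(C)C)cc3)C1 | intermediate
22 | C8=C9 enone, C4 O-TMS | C1=CC(=O)[C@]2(C)CC[C@](O[Si](C)(C)C)(C(C)C)[C@@H]2[C@H](OC(=O)c3ccc(O[Si](C(C)C)(C(C)C)C(C)C)cc3)C1 | intermediate
23 | 8-methyl C9=C10 TMS enol ether (8β-methyl expected, either C8 epimer serves) | C[C@H]1C=C(O[Si](C)(C)C)[C@]2(C)CC[C@](O[Si](C)(C)C)(C(C)C)[C@@H]2[C@H](OC(=O)c3ccc(O[Si](C(C)C)(C(C)C)C(C)C)cc3)C1 | intermediate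
24 | 8-methyl C8=C9 enone, C4 O-TMS | CC1=CC(=O)[C@]2(C)CC[C@](O[Si](C)(C)C)(C(C)C)[C@@H]2[C@H](OC(=O)c3ccc(O[Si](C(C)C)(C(C)C)C(C)C)cc3)C1 | intermediate
25 | 10α-allylic alcohol (10S) | CC1=C[C@H](O)[C@]2(C)CC[C@](O[Si](C)(C)C)(C(C)C)[C@@H]2[C@H](OC(=O)c3ccc(O[Si](C(C)C)(C(C)C)C(C)C)cc3)C1 | intermediate
26 | 3-methylbutanoyl chloride | CC(C)CC(=O)Cl | starting material
27 | 10α-isovalerate, C4 O-TMS, phenol O-TIPS | CC1=C[C@H](OC(=O)CC(C)C)[C@]2(C)CC[C@](O[Si](C)(C)C)(C(C)C)[C@@H]2[C@H](OC(=O)c3ccc(O[Si](C(C)C)(C(C)C)C(C)C)cc3)C1 | intermediate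
28 | (1R,4S,5S,6R,10S)-4-hydroxy-6-(4-hydroxybenzoyloxy)-10-(3-methylbutanoyloxy)dauc-8-ene | CC1=C[C@H](OC(=O)CC(C)C)[C@]2(C)CC[C@](O)(C(C)C)[C@@H]2[C@H](OC(=O)c2ccc(O)cc2)C1 | target

Total step count: 19. Longest linear sequence: 18 steps (steps 1–6 and 8–19). Step 7 is a one-step side branch.

Steps most likely to fail

Step 3. The enamine may not reach the strained five-ring transition state, so turnover stalls at reversible bridged ketols. It may also distinguish the two ring carbonyls poorly, so enantioselectivity is low. The fallback uses known chemistry, sets out from 5 and returns at 7.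
- Triketone 5 is closed without induction by the ordinary 1,4-diketone condensation (pyrrolidinium acetate, toluene, reflux) to the racemic enedione F1.
- Selective ketalisation of the C10 ketone with (2R,3R)-butane-2,3-diol (TsOH cat., benzene, Dean–Stark) gives the (1R)-butanediol ketal F2 and the (1S)-butanediol ketal F3.
- These diastereomers are separated by chromatography or crystallisation.
- Hydrolysis of F2 (1 M HCl, THF) gives 7.

Step 6. Oxygen transfer may go to the C3=C4 end of the dienol ether, which gives α-hydroxylation with deconjugation. It may also show poor facial selectivity at C6. The fallback sets out from 9 and returns at 14.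
- NBS (THF, −78 °C) halogenates the γ terminus of the dienol ether, a reaction that is reliably γ-selective. By the same facial argument it gives the 6β-bromo enone F4.
- SN2 displacement with the potassium salt of 13 (18-crown-6, MeCN, anhydrous) inverts C6 and gives 14 directly. Compound 10 and the Mitsunobu step are bypassed.

Step 17. Facial selectivity at C10 may be poor, or hydride may be delivered from the α face if the seven-membered ring adopts its alternative fold. The fallback sets out from 24 and returns at 27.
- The reduction is run to the epimeric 10β-allylic alcohol F5.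
- F5 is esterified with 3-methylbutanoic acid under Mitsunobu conditions (PPh3, DIAD, toluene). This inverts C10 and installs the isovalerate in one operation, giving 27.
- Any 25 formed alongside is acylated as in step 18, so both epimers converge.

Further compounds
F1 | step 3 | racemic enedione | CC(C)C1=C2CCCCC(=O)C2(C)CC1=O
F2 | step 3 | (1R)-butanediol ketal (C10 ketal of 7 with (2R,3R)-butane-2,3-diol) | C1CC2(O[C@H](C)[C@@H](C)O2)[C@]3(C)CC(=O)C(C(C)C)=C3CC1
F3 | step 3 | (1S)-butanediol ketal (diastereomer of F2, discarded) | C1CC2(O[C@H](C)[C@@H](C)O2)[C@@]3(C)CC(=O)C(C(C)C)=C3CC1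
F4 | step 6 | 6β-bromo enone, C10 ketal | C1CC2(OCCO2)[C@]3(C)CC(=O)C(C(C)C)=C3[C@@H](Br)C1
F5 | step 17 | 10β-allylic alcohol (C10 epimer of 25) | CC1=C[C@@H](O)[C@]2(C)CC[C@](O[Si](C)(C)C)(C(C)C)[C@@H]2[C@H](OC(=O)c3ccc(O[Si](C(C)C)(C(C)C)C(C)C)cc3)C1
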